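**Retrosynthetic overview**

1. Target ⇒ cut one aryl–CH2 bond of the methylene bridge: the ring A phenol carrying the finished chiral side chain, plus the ortho-quinone methide of ring B released from its Mannich base.
2. Ring A phenol ⇒ key step: direct C-alkylation of mirror-symmetric 2,4,6-trihydroxyisobutyrophenone with (S)-2-isopropenyloxirane. The C–C bond forms through a dearomatised cyclohexadienone, one of two equivalent ring CH positions is used, and the epoxide C–O stereocentre becomes the (R)-carbinol.
3. (S)-Epoxide ⇒ hydrolytic kinetic resolution of the racemate ⇐ methacrolein + sulfonium methylide.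
4. Ring B ⇒ para-selective O-methylation ⇐ acetylation of 2-methylphloroglucinol; the ring A ketone ⇐ isobutyrylation of phloroglucinol.
5. Rings: both benzene rings are bought. The only ring made is the oxirane, which is opened again in the key step. Ring A is elaborated first and ring B is attached last.

Assumption: the stereocentre is read from the SMILES as (R), and enantiopure 2-(prop-1-en-2-yl)oxirane is treated as not purchasable and is made.

**Route**

Step 1
Reactants: 1 phloroglucinol (benzene-1,3,5-triol)
Product: 2 1-(2,4,6-trihydroxyphenyl)-2-methylpropan-1-one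
Conditions: i-PrCOCl (1.05 equiv), AlCl3 (3.5 equiv), PhNO2/CH2Cl2, 0 °C → rt; aq. HCl
Reagents that add atoms: isobutyryl chloride, CC(C)C(Cl)=O
Why: Friedel–Crafts acylation of the threefold-symmetric, very electron-rich ring stops at one acyl group because the chelated aryl ketone (as its AlCl3 complex) is deactivated.

Step 2
Reactants: 3 methacrolein (2-methylprop-2-enal)
Product: 4 rac-2-(prop-1-en-2-yl)oxirane
Conditions: Me3S+ I− (1.1 equiv), NaH (1.1 equiv), DMSO/THF, −5 °C → rt; fractional distillation
Reagents that add atoms: trimethylsulfonium iodide, C[S+](C)C.[I-]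
Why: Corey–Chaykovsky epoxidation, in which dimethylsulfonium methylide adds 1,2 to the enal carbonyl and the betaine closes to the vinyl oxirane with loss of Me2S.

Step 3
Reactants: 4 rac-2-(prop-1-en-2-yl)oxirane
Product: 5 (S)-2-(prop-1-en-2-yl)oxirane
Conditions: (S,S)-(salen)Co(OAc) (0.5 mol%, trivalent cobalt; salen = N,N'-bis(3,5-di-tert-butylsalicylidene)cyclohexane-1,2-diamine dianion), H2O (0.55 equiv), neat, 0 °C → rt, 16 h; vacuum transfer
Reagents that add atoms: none
Why: Jacobsen hydrolytic kinetic resolution, in which the (S,S) catalyst hydrates the (R)-epoxide much faster (same sense as for propylene oxide and butadiene monoepoxide), so the unreacted volatile epoxide is recovered as the (S)-enantiomer in up to 50% yield and high ee; this sets the only stereocentre of the route.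

Step 4 (key step)
Reactants: 2 1-(2,4,6-trihydroxyphenyl)-2-methylpropan-1-one (3 equiv, excess recovered), 5 (S)-2-(prop-1-en-2-yl)oxirane
Product: 7 1-{2,4,6-trihydroxy-3-[(2R)-2-hydroxy-3-methylbut-3-en-1-yl]phenyl}-2-methylpropan-1-one, via cyclohexadienone 6 (not isolated)
Conditions: LiOH (6 equiv), H2O/CF3CH2OH 1:1, 45 °C, 24 h, sealed; 1 M HCl to pH 5 at 0 °C
Reagents that add atoms: none
Why: Proposed new method: the lithium dianion of 2 has β-dicarbonyl-enolate character and its oxygens are masked by hydrogen bonding to water/trifluoroethanol, so one of its two equivalent ring carbons attacks the unhindered CH2 of 5 in an SN2 opening (dearomatised dienone 6, then tautomerisation), which breaks the mirror symmetry of 2 and carries the untouched C–O stereocentre of 5 over as the (R)-carbinol; the closest known chemistry is the C-alkylation of acylphloroglucinol anions by prenyl bromide or methyl iodide in protic alkaline media (Kornblum-type solvent control of ambident phenoxides) and the terminal SN2 opening of vinyl oxiranes by malonate-type enolates.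

Step 5
Reactants: 8 2-methylbenzene-1,3,5-triol (2,4,6-trihydroxytoluene)
Product: 9 1-(2,4,6-trihydroxy-3-methylphenyl)ethan-1-one
Conditions: AcCl (1.05 equiv), AlCl3 (3.5 equiv), PhNO2/CH2Cl2, 0 °C → rt; aq. HCl
Reagents that add atoms: acetyl chloride, CC(Cl)=O
Why: Friedel–Crafts acylation gives a single mono-ketone because the two free ring positions of 8 are equivalent and the chelated product is deactivated.

Step 6
Reactants: 9 1-(2,4,6-trihydroxy-3-methylphenyl)ethan-1-one
Product: 10 1-(2,6-dihydroxy-4-methoxy-3-methylphenyl)ethan-1-one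
Conditions: Me2SO4 (1.0 equiv), K2CO3 (1.0 equiv), acetone, 0 °C → rt
Reagents that add atoms: dimethyl sulfate, COS(=O)(=O)OC
Why: Williamson O-methylation favours the 4-OH, which is the most acidic (para to the acetyl) and the only hydroxyl not held in the hydrogen-bond chelate with the carbonyl, and one equivalent of Me2SO4 limits over-methylation.

Step 7
Reactants: 10 1-(2,6-dihydroxy-4-methoxy-3-methylphenyl)ethan-1-one, 7 1-{2,4,6-trihydroxy-3-[(2R)-2-hydroxy-3-methylbut-3-en-1-yl]phenyl}-2-methylpropan-1-one
Product: 13 1-{3-[(3-acetyl-2,4-dihydroxy-6-methoxy-5-methylphenyl)methyl]-2,4,6-trihydroxy-5-[(2R)-2-hydroxy-3-methylbut-3-en-1-yl]phenyl}-2-methylpropan-1-one (target), via Mannich base 11 (not isolated), via ortho-quinone methide 12 (not isolated)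
Conditions: 10, CH2=NMe2+ I− (1.0 equiv), NaOAc (1.1 equiv), MeCN, rt, 2 h; then 7 (1.0 equiv), 80 °C, 6 h
Reagents that add atoms: N,N-dimethylmethyleneiminium iodide (Eschenmoser's salt), C=[N+](C)C.[I-]
Why: Mannich aminomethylation at the only free carbon of 10, thermal loss of Me2NH to the dearomatised ortho-quinone methide 12, and Michael (Friedel–Crafts-type) addition of the only free ring carbon of 7 with rearomatisation give the unsymmetrical diarylmethane without homodimers, under near-neutral conditions that leave the allylic (R)-carbinol untouched.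

**Compound list**

1 | phloroglucinol (benzene-1,3,5-triol) | Oc1cc(O)cc(O)c1 | starting material
2 | 1-(2,4,6-trihydroxyphenyl)-2-methylpropan-1-one | CC(C)C(=O)c1c(O)cc(O)cc1O | intermediate
3 | methacrolein (2-methylprop-2-enal) | CC(=C)C=O | starting material
4 | rac-2-(prop-1-en-2-yl)oxirane | C=C(C)C1CO1 | intermediate
5 | (S)-2-(prop-1-en-2-yl)oxirane | C=C(C)[C@H]1CO1 | intermediate
6 | 3,5-dihydroxy-6-[(2R)-2-hydroxy-3-methylbut-3-en-1-yl]-4-(2-methylpropanoyl)cyclohexa-2,4-dien-1-one (both epimers at the ring sp3 carbon, not isolated) | CC(C)C(=O)C1=C(O)C(C[C@@H](O)C(C)=C)C(=O)C=C1O | intermediate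
7 | 1-{2,4,6-trihydroxy-3-[(2R)-2-hydroxy-3-methylbut-3-en-1-yl]phenyl}-2-methylpropan-1-one | CC(C)C(=O)c1c(O)cc(O)c(C[C@@H](O)C(C)=C)c1O | intermediate
8 | 2-methylbenzene-1,3,5-triol (2,4,6-trihydroxytoluene) | Cc1c(O)cc(O)cc1O | starting material
9 | 1-(2,4,6-trihydroxy-3-methylphenyl)ethan-1-one | CC(=O)c1c(O)cc(O)c(C)c1O | intermediate
10 | 1-(2,6-dihydroxy-4-methoxy-3-methylphenyl)ethan-1-one | CC(=O)c1c(O)cc(OC)c(C)c1O | intermediate
11 | 1-{3-[(dimethylamino)methyl]-2,6-dihydroxy-4-methoxy-5-methylphenyl}ethan-1-one (not isolated) | CC(=O)c1c(O)c(CN(C)C)c(OC)c(C)c1O | intermediate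
12 | 2-acetyl-3-hydroxy-5-methoxy-4-methyl-6-methylidenecyclohexa-2,4-dien-1-one (not isolated) | C=C1C(=O)C(C(C)=O)=C(O)C(C)=C1OC | intermediate
13 | 1-{3-[(3-acetyl-2,4-dihydroxy-6-methoxy-5-methylphenyl)methyl]-2,4,6-trihydroxy-5-[(2R)-2-hydroxy-3-methylbut-3-en-1-yl]phenyl}-2-methylpropan-1-one | C=C(C)[C@H](O)Cc1c(O)c(Cc2c(O)c(C(C)=O)c(O)c(C)c2OC)c(O)c(C(=O)C(C)C)c1O | target

**Step count and risks**

Total steps: 7. Longest linear sequence: 4 (steps 2, 3, 4, 7, from methacrolein).

Steps most likely to fail:

Step 4. The phenoxide may attack the epoxide through oxygen (aryl 2-hydroxyalkyl ethers), or the epoxide may be opened at its allylic carbon, or alkylated twice. The fallback sets out from 2 and comes back at 7; it makes the stereocentre on the ring instead of bringing it in. 2 is C-prenylated with prenyl bromide in aqueous KOH at 0 °C to 1-[2,4,6-trihydroxy-3-(3-methylbut-2-en-1-yl)phenyl]-2-methylpropan-1-one F1. The three phenols are silylated (TBSOTf, 2,6-lutidine) to 1-[2,4,6-tris(tert-butyldimethylsilyloxy)-3-(3-methylbut-2-en-1-yl)phenyl]-2-methylpropan-1-one F2. Shi epoxidation of the trisubstituted alkene (D-fructose-derived ketone, Oxone 2KHSO5·KHSO4·K2SO4, pH 10.5, 0 °C) gives 1-[2,4,6-tris(tert-butyldimethylsilyloxy)-3-{[(2R)-3,3-dimethyloxiran-2-yl]methyl}phenyl]-2-methylpropan-1-one F3. Isomerisation of the epoxide with diethylaluminium 2,2,6,6-tetramethylpiperidide (proton taken from a methyl group, secondary C–O bond untouched) gives 1-{2,4,6-tris(tert-butyldimethylsilyloxy)-3-[(2R)-2-hydroxy-3-methylbut-3-en-1-yl]phenyl}-2-methylpropan-1-one F4. Bu4NF/AcOH then removes the silyl groups to give 7.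

Step 6. Methylation may also occur at a hydroxyl ortho to the acetyl, or twice. The fallback sets out from 9 and comes back at 10. Exhaustive methylation (excess Me2SO4, K2CO3, acetone, reflux) gives 1-(2,4,6-trimethoxy-3-methylphenyl)ethan-1-one F5. AlCl3 in chlorobenzene (or BCl3 in CH2Cl2) then cleaves only the two methoxy groups ortho to the acetyl through carbonyl chelation and leaves the para methoxy group, giving 10.

Step 7. The quinone methide may be trapped by the side-chain alcohol or a phenol oxygen, or the side chain may not tolerate the heating. The fallback sets out from 2 and 11 (made from 10 as in step 7) and comes back at 13; it builds the bridge before the side chain exists. 11 is heated with 2 (3 equiv) in MeCN to give 1-{3-[(3-acetyl-2,4-dihydroxy-6-methoxy-5-methylphenyl)methyl]-2,4,6-trihydroxyphenyl}-2-methylpropan-1-one F6. F6 has a single free ring CH and is alkylated with 5 under the conditions of step 4 to give 13 directly.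

**Further compounds**

F1 | step 4 | 1-[2,4,6-trihydroxy-3-(3-methylbut-2-en-1-yl)phenyl]-2-methylpropan-1-one | CC(C)C(=O)c1c(O)cc(O)c(CC=C(C)C)c1O
F2 | step 4 | 1-[2,4,6-tris(tert-butyldimethylsilyloxy)-3-(3-methylbut-2-en-1-yl)phenyl]-2-methylpropan-1-one | CC(C)C(=O)c1c(O[Si](C)(C)C(C)(C)C)cc(O[Si](C)(C)C(C)(C)C)c(CC=C(C)C)c1O[Si](C)(C)C(C)(C)C
F3 | step 4 | 1-[2,4,6-tris(tert-butyldimethylsilyloxy)-3-{[(2R)-3,3-dimethyloxiran-2-yl]methyl}phenyl]-2-methylpropan-1-one | CC(C)C(=O)c1c(O[Si](C)(C)C(C)(C)C)cc(O[Si](C)(C)C(C)(C)C)c(C[C@@H]2C(C)(C)O2)c1O[Si](C)(C)C(C)(C)C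
F4 | step 4 | 1-{2,4,6-tris(tert-butyldimethylsilyloxy)-3-[(2R)-2-hydroxy-3-methylbut-3-en-1-yl]phenyl}-2-methylpropan-1-one | CC(C)C(=O)c1c(O[Si](C)(C)C(C)(C)C)cc(O[Si](C)(C)C(C)(C)C)c(C[C@@H](O)C(C)=C)c1O[Si](C)(C)C(C)(C)C
F5 | step 6 | 1-(2,4,6-trimethoxy-3-methylphenyl)ethan-1-one | CC(=O)c1c(OC)cc(OC)c(C)c1OC
F6 | step 7 | 1-{3-[(3-acetyl-2,4-dihydroxy-6-methoxy-5-methylphenyl)methyl]-2,4,6-trihydroxyphenyl}-2-methylpropan-1-one | CC(C)C(=O)c1c(O)cc(O)c(Cc2c(O)c(C(C)=O)c(O)c(C)c2OC)c1O
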